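**Assumption (remark on the chemistry):** the C2 hemiketal of the target is taken to lose its configuration only through base-promoted ring–chain tautomerism (opening of O1–C2 to the 2-hydroxyaryl 1,2-diketone). It is therefore treated as configurationally stable in the absence of base and is set free only in the last step, under weakly acidic conditions.

## Structural features

The target is a 4-methylbenzofuran-3(2H)-one in which C2 carries a hydroxyl group and a C15 chain. C2 is thus a cyclic hemiketal carbon held between the ring oxygen O1 and the aryl ketone C3, and it is the only stereocentre (R). The chain is joined through C1′ and holds two trisubstituted (E)-alkenes (C2′=C3′, C6′=C7′), a cross-conjugated dienone (C6′=C7′–C8′(=O)–C9′=C10′, 9′E) and a tertiary allylic alcohol at C11′. The arene is 1,2,3-trisubstituted (O1 on C7a, the acyl carbon C3 on C3a, methyl on C4), a pattern that is bought more easily than made. The fragile point is the hemiketal: whenever the C2 alkoxide forms, the O1–C2 bond can open, which erases the stereocentre and invites benzilic-acid-type rearrangement. In addition, the dienone is a twofold Michael acceptor and the two isolated trisubstituted alkenes exclude electrophilic oxidants once the chain is in place. The real difficulty is therefore to create C2 as one enantiomer in a form that cannot ring-open, on a molecule that must carry this chain. The key step exploits the fact that C2 is at once α to C3=O, doubly oxygenated (O1 and the hydroxyl oxygen) and homoallylic to C2′=C3′: with H in place of the chain and silicon on the hydroxyl oxygen, deprotonation gives a flat, aromatic 2-silyloxy-3-oxidobenzofuran whose C2 is a masked acyl anion of the open diketone, and C1′ is the free terminus of an allyl unit.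

## Logic of the disconnections

**16 ⇒ 15.** The two O–Si bonds (on the C2 oxygen and the C11′ oxygen) are cut. The free hemiketal then appears only in the last operation, and the stereocentre travels as a silyl ketal that cannot ring-open. The demand on the forward step is that no base is present and that both silyl ethers fall together.

**15 ⇒ 4 + 14 (key).** The C2–C1′ bond is cut, with C2 as nucleophile and C1′ as the terminus of a π-allyl electrophile. This one bond joins the two halves of the molecule and creates the only stereocentre, already in its locked form. The gain is from a 24-carbon, fully functionalised ketal to a racemic nine-carbon protected glyoxal hemiacetal and an achiral chain; the racemic C2–H centre of 4 is erased in the enolate, so the step is enantioconvergent. The forward step must give C- rather than O-allylation, attack at C1′ rather than C3′, retention of the 2′E geometry, control of the enolate face, and it must leave the dienone alone.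

**14 ⇒ 13.** The C8′=O π bond is retraced to a carbinol. The ketone is needed only after the C8′–C9′ bond exists, and an alcohol is what a 1,2-addition delivers. The demand is an oxidant that touches only a doubly allylic alcohol.

**13 ⇒ 8 + 10 (through 11 and 12).** The C8′–C9′ bond is cut. The (E)-C9′=C10′ geometry then comes from syn-hydrometalation of a terminal alkyne, and both pieces derive from commodity chemicals. The alkenyl metal must add 1,2 to an enal and ignore the allylic carbonate.

**8 ⇒ 6 ⇒ 5.** The C8′–O bond (allylic C–H oxidation) and the carbonate C–O bond are cut. Compound 5 already holds both trisubstituted alkenes with the correct geometry, so no olefination is needed. The oxidation must select the (E)-methyl group of the distal alkene.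

**10 ⇒ 9.** The O–Si bond is cut; the tertiary alcohol is masked only to survive hydrometalation.

**4 ⇒ 3 ⇒ 1 (through 2).** The O–Si bond is cut, then the oxidation level of C2 and the O1–C2 bond. Compound 1 is bought with the contiguous O/acyl/methyl pattern, its acetyl methyl becomes C2 at the aldehyde level, and the ring closes by itself. The oxidation must stay on the acetyl methyl and the silylation on the hemiacetal hydroxyl.

## Other disconnections considered

**Alternative 1:** (first to mind) Cut of the C2–OH bond, made last. The forward key step would be an enantioselective α-hydroxylation of the C2–H benzofuranone A1, which already carries the chain. The chosen plan is preferred on mechanistic grounds. An enolate oxidation delivers the C2 alkoxide, which is exactly the species that opens to the achiral phenoxide–diketone, so the stereocentre would be born under the conditions that destroy it. Electrophilic oxygen-transfer reagents are also not orthogonal to the two trisubstituted alkenes of A1. The chosen plan forms the centre by C–C bond formation, as a silyl ketal, and never passes through the alkoxide.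

**Alternative 2:** Biomimetic ring contraction. The cut is the O1–C2 closure after excision of one carbonyl carbon. The 3-alkyl-4-hydroxy-5-methylcoumarin A2 would be oxygenated at C3 and the lactone opened; decarboxylative fragmentation would give the 2-hydroxyaryl 1,2-diketone A3, which closes by itself to racemic 16. The closure is not under any control, so a resolution must follow, for example an acylative dynamic kinetic resolution to the ester A4. Removal of that acyl group needs a nucleophile or base and re-exposes the labile centre. The oxidant would also have to distinguish the coumarin enol from two trisubstituted alkenes. The chosen plan is shorter and sets the centre in the step that joins the fragments.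

**Alternative 3:** Cut of the C2–C3 ring bond. An N-heterocyclic-carbene-catalysed intramolecular acylation (cross-benzoin type) of the 2-formyl-3-methylphenyl ester A5 would add the acyl-anion equivalent of the aldehyde to the ester carbonyl, and the tetrahedral adduct is the alkoxide of 16. The chosen plan is preferred because that adduct can expel the phenoxide before the catalyst leaves, so the configuration would pass through an achiral diketone. In addition, the β,γ-unsaturated aryl ester A5 has acidic α-hydrogens and is prone to conjugation or ketene formation under the basic carbene conditions. Enantiocontrol cannot be defended from the mechanism.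

Key step: step 8

## Steps

**Step 1**
Reactants: 1 1-(2-hydroxy-6-methylphenyl)ethan-1-one
Product: 3 2-hydroxy-4-methylbenzofuran-3(2H)-one (racemic), via arylglyoxal 2 (not isolated)
Conditions: SeO2 (1.3 equiv), 1,4-dioxane/H2O, 90 °C
Reagents that add atoms: selenium dioxide, O=[Se]=O
Why: Riley oxidation of the aryl methyl ketone to the arylglyoxal 2, which should close at once onto the ortho phenol to the five-membered hemiacetal; the new C2 centre is racemic and is erased later in the enolate.

**Step 2**
Reactants: 3 2-hydroxy-4-methylbenzofuran-3(2H)-one
Product: 4 2-((tert-butyldimethylsilyl)oxy)-4-methylbenzofuran-3(2H)-one (racemic)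
Conditions: TBSCl (1.1 equiv), imidazole, CH2Cl2, 0 °C
Reagents that add atoms: tert-butyldimethylsilyl chloride, CC(C)(C)[Si](C)(C)Cl
Why: O-silylation of the hemiacetal hydroxyl of the dominant ring tautomer should give a protected glyoxal hemiacetal with one acidic C2–H.

**Step 3**
Reactants: 5 geraniol
Product: 6 tert-butyl ((2E)-3,7-dimethylocta-2,6-dien-1-yl) carbonate
Conditions: Boc2O, n-Bu4NHSO4 (cat.), aq. NaOH, CH2Cl2, 0 °C to rt
Reagents that add atoms: di-tert-butyl dicarbonate, CC(C)(C)OC(=O)OC(=O)OC(C)(C)C
Why: Phase-transfer O-acylation of the primary allylic alcohol; the alkene geometry is not touched and the carbonate is the leaving group of step 8.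

**Step 4**
Reactants: 6 tert-butyl ((2E)-3,7-dimethylocta-2,6-dien-1-yl) carbonate
Product: 8 tert-butyl ((2E,6E)-3,7-dimethyl-8-oxoocta-2,6-dien-1-yl) carbonate, via allylic alcohol 7 (not isolated)
Conditions: SeO2 (cat.), t-BuOOH, salicylic acid (cat.), CH2Cl2, rt; then MnO2, CH2Cl2, rt
Reagents that add atoms: tert-butyl hydroperoxide, CC(C)(C)OO; selenium dioxide (catalytic oxygen carrier), O=[Se]=O
Why: SeO2/t-BuOOH allylic oxidation (ene reaction, then [2,3]-sigmatropic shift) should act on the more electron-rich distal alkene and on its (E)-methyl group, giving the (E)-allylic alcohol 7; MnO2 then oxidises the allylic alcohol to the enal without change of geometry.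

**Step 5**
Reactants: 9 2-methylbut-3-yn-2-ol
Product: 10 triethyl((2-methylbut-3-yn-2-yl)oxy)silane
Conditions: TESOTf, 2,6-lutidine, CH2Cl2, 0 °C
Reagents that add atoms: triethylsilyl trifluoromethanesulfonate, CC[Si](CC)(CC)OS(=O)(=O)C(F)(F)F
Why: Silylation of a hindered tertiary alcohol with the silyl triflate; the ether is needed for the hydrozirconation.

**Step 6**
Reactants: 10 triethyl((2-methylbut-3-yn-2-yl)oxy)silane; 8 tert-butyl ((2E,6E)-3,7-dimethyl-8-oxoocta-2,6-dien-1-yl) carbonate
Product: 13 tert-butyl ((2E,6E,9E)-8-hydroxy-3,7,11-trimethyl-11-((triethylsilyl)oxy)dodeca-2,6,9-trien-1-yl) carbonate (racemic at C8), via alkenylzirconocene chloride 11 (not isolated), via methyl alkenylzinc 12 (not isolated)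
Conditions: 10, Cp2Zr(H)Cl, CH2Cl2, rt; Me2Zn, −65 °C; then 8, 0 °C; aq. NH4Cl
Reagents that add atoms: none
Why: Syn-hydrozirconation puts zirconium on the terminal carbon and fixes the (E)-alkene; zirconium-to-zinc transmetalation gives an alkenylzinc that should add 1,2 to the enal and leave carbonate and silyl ether alone; the new carbinol centre is racemic and is removed in step 7.

**Step 7**
Reactants: 13 tert-butyl ((2E,6E,9E)-8-hydroxy-3,7,11-trimethyl-11-((triethylsilyl)oxy)dodeca-2,6,9-trien-1-yl) carbonate
Product: 14 tert-butyl ((2E,6E,9E)-3,7,11-trimethyl-8-oxo-11-((triethylsilyl)oxy)dodeca-2,6,9-trien-1-yl) carbonate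
Conditions: MnO2 (excess), CH2Cl2, rt
Reagents that add atoms: none
Why: Neutral, heterogeneous oxidation that is selective for the doubly allylic alcohol should give the cross-conjugated dienone with all alkene geometries kept.

**Step 8**
Reactants: 4 2-((tert-butyldimethylsilyl)oxy)-4-methylbenzofuran-3(2H)-one (racemic); 14 tert-butyl ((2E,6E,9E)-3,7,11-trimethyl-8-oxo-11-((triethylsilyl)oxy)dodeca-2,6,9-trien-1-yl) carbonate
Product: 15 (S)-2-((tert-butyldimethylsilyl)oxy)-4-methyl-2-((2E,6E,9E)-3,7,11-trimethyl-8-oxo-11-((triethylsilyl)oxy)dodeca-2,6,9-trien-1-yl)benzofuran-3(2H)-one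
Conditions: [Pd2(dba)3]·CHCl3 (2.5 mol%), trans-DACH-phenyl bis(2-diphenylphosphinobenzamide) ligand (7.5 mol%; the antipode that gives the 2S ketal), toluene, 0 °C to rt, degassed
Reagents that add atoms: none
Why: Tsuji–Trost asymmetric allylic alkylation: the Pd(0)–ligand complex ionises the primary allylic carbonate of 14 to a cationic η3-allyl complex (C1′–C3′), and the tert-butoxide set free with CO2 removes the C2–H of 4, so that both enantiomers of 4 converge on one flat, aromatic 2-silyloxy-3-oxidobenzofuran. This stabilised enolate should attack outer-sphere, anti to palladium, at the unsubstituted terminus C1′, because attack at the fully substituted C3′ would join two quaternary-type centres; the linear product with retained 2′E geometry is expected as long as capture is faster than π–σ–π isomerisation through C3′. The C2 stereocentre is controlled by the C2-symmetric diphosphine, whose chiral pocket admits the enolate to the allyl terminus with one face only, the bulky OTBS group and the fused arene being placed differently in the two diastereomeric transition states; the sense of induction is fixed by the choice of ligand antipode and is written for the 2S silyl ketal, which has the spatial arrangement of (R)-16. No ring is closed; the furan ring of the nucleophile is dearomatised as the C3–O⁻ becomes the C3 ketone. The closest known reaction type is the Pd-catalysed asymmetric prenylation and geranylation of 3-substituted oxindole enolates, together with the allylation of α-oxygenated cyclic ketone enolates, which give linear products with a new tetrasubstituted centre. C- over O-allylation is expected because O-allylation at O3 would be reversible under Pd(0) (phenoxide-like leaving group) while C-allylation is not. The dienone of 14 should be spared because both of its β-carbons are hindered (C6′ trisubstituted, C10′ next to the quaternary C11′) and the enolate exists only as the counter-ion of the π-allyl complex; the ketal oxygen stays silylated because no free alkoxide or fluoride is present.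

**Step 9**
Reactants: 15 (S)-2-((tert-butyldimethylsilyl)oxy)-4-methyl-2-((2E,6E,9E)-3,7,11-trimethyl-8-oxo-11-((triethylsilyl)oxy)dodeca-2,6,9-trien-1-yl)benzofuran-3(2H)-one
Product: 16 (R)-2-hydroxy-2-((2E,6E,9E)-11-hydroxy-3,7,11-trimethyl-8-oxododeca-2,6,9-trien-1-yl)-4-methylbenzofuran-3(2H)-one
Conditions: HF·pyridine, THF, 0 °C; quench with Me3SiOMe, evaporate
Reagents that add atoms: none
Why: Fluoride-mediated Si–O cleavage in an acidic medium should remove the activated ketal silyl ether and the tertiary TES ether without forming the C2 alkoxide; the C2–O bond is not broken, so the configuration is retained (the descriptor changes from S to R only because the two oxygens exchange CIP priority when Si is replaced by H).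

## Compound list

1 | 1-(2-hydroxy-6-methylphenyl)ethan-1-one | CC(=O)c1c(C)cccc1O | starting material
2 | 2-(2-hydroxy-6-methylphenyl)-2-oxoacetaldehyde | O=CC(=O)c1c(C)cccc1O | intermediate
3 | 2-hydroxy-4-methylbenzofuran-3(2H)-one (racemic) | OC1Oc2cccc(C)c2C1=O | intermediate
4 | 2-((tert-butyldimethylsilyl)oxy)-4-methylbenzofuran-3(2H)-one (racemic) | CC(C)(C)[Si](C)(C)OC1Oc2cccc(C)c2C1=O | intermediate
5 | geraniol, (2E)-3,7-dimethylocta-2,6-dien-1-ol | CC(C)=CCC/C(C)=C/CO | starting material
6 | tert-butyl ((2E)-3,7-dimethylocta-2,6-dien-1-yl) carbonate | CC(C)=CCC/C(C)=C/COC(=O)OC(C)(C)C | intermediate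
7 | tert-butyl ((2E,6E)-8-hydroxy-3,7-dimethylocta-2,6-dien-1-yl) carbonate | OC/C(C)=C/CC/C(C)=C/COC(=O)OC(C)(C)C | intermediate
8 | tert-butyl ((2E,6E)-3,7-dimethyl-8-oxoocta-2,6-dien-1-yl) carbonate | O=C/C(C)=C/CC/C(C)=C/COC(=O)OC(C)(C)C | intermediate
9 | 2-methylbut-3-yn-2-ol | CC(C)(O)C#C | starting material
10 | triethyl((2-methylbut-3-yn-2-yl)oxy)silane | CC[Si](CC)(CC)OC(C)(C)C#C | intermediate
11 | chlorobis(cyclopentadienyl)[(E)-3-methyl-3-((triethylsilyl)oxy)but-1-en-1-yl]zirconium | CC[Si](CC)(CC)OC(C)(C)/C=C/[Zr](Cl)(C1C=CC=C1)C1C=CC=C1 | intermediate
12 | methyl[(E)-3-methyl-3-((triethylsilyl)oxy)but-1-en-1-yl]zinc | CC[Si](CC)(CC)OC(C)(C)/C=C/[Zn]C | intermediate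
13 | tert-butyl ((2E,6E,9E)-8-hydroxy-3,7,11-trimethyl-11-((triethylsilyl)oxy)dodeca-2,6,9-trien-1-yl) carbonate (racemic at C8) | CC[Si](CC)(CC)OC(C)(C)/C=C/C(O)/C(C)=C/CC/C(C)=C/COC(=O)OC(C)(C)C | intermediate
14 | tert-butyl ((2E,6E,9E)-3,7,11-trimethyl-8-oxo-11-((triethylsilyl)oxy)dodeca-2,6,9-trien-1-yl) carbonate | CC[Si](CC)(CC)OC(C)(C)/C=C/C(=O)/C(C)=C/CC/C(C)=C/COC(=O)OC(C)(C)C | intermediate
15 | (S)-2-((tert-butyldimethylsilyl)oxy)-4-methyl-2-((2E,6E,9E)-3,7,11-trimethyl-8-oxo-11-((triethylsilyl)oxy)dodeca-2,6,9-trien-1-yl)benzofuran-3(2H)-one | C/C(=C\C[C@@]1(O[Si](C)(C)C(C)(C)C)Oc2cccc(C)c2C1=O)CC/C=C(\C)C(=O)/C=C/C(C)(C)O[Si](CC)(CC)CC | intermediate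
16 | (R)-2-hydroxy-2-((2E,6E,9E)-11-hydroxy-3,7,11-trimethyl-8-oxododeca-2,6,9-trien-1-yl)-4-methylbenzofuran-3(2H)-one | C/C(=C\C[C@@]1(O)Oc2cccc(C)c2C1=O)CC/C=C(\C)C(=O)/C=C/C(C)(C)O | target

## Step count and least certain steps

Total step count: 9. Longest linear sequence: 6 steps (5 → 6 → 8 → 13 → 14 → 15 → 16; steps 3, 4, 6, 7, 8 and 9).

**Step 8 (key step).** The most likely failure is poor discrimination between the two faces of the flat enolate, since the stereocentre is formed on the nucleophile, away from the metal, and the two flanks of C2 (O1 and C3–O⁻) are electronically alike. Second to this are loss of the 2′E geometry or attack at C3′ if capture of the π-allyl complex is slow. Fallback: the same two compounds, 4 and 14, would be coupled with an achiral catalyst (Pd(PPh3)4, toluene) to the racemic silyl ketal F1. This compound is configurationally locked and would be resolved by preparative chromatography on a chiral stationary phase; the fallback sets out from 4 and 14 and returns to the route at 15.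

**Step 2.** Silylation may take place at the phenol of the ring-opened tautomer, or a second silyl group may enter through the enol, because the hemiacetal, its open form and its enol are all accessible in the presence of an amine. Fallback: a Rubottom oxidation would build the same C2–O–Si unit from the other side. Starting from 1, α-bromination with CuBr2 would give 2-bromo-1-(2-hydroxy-6-methylphenyl)ethan-1-one F2, and ring closure with NaOAc would give 4-methylbenzofuran-3(2H)-one F3. TBSOTf/Et3N would give tert-butyldimethyl((4-methylbenzofuran-3-yl)oxy)silane F4, whose epoxidation with dimethyldioxirane and 1,4-silyl shift from O3 to O2 would rejoin the route at 4.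

**Step 6.** Transmetalation from zirconium to zinc may be incomplete, and methyl transfer to the aldehyde may compete, because the alkenyl(methyl)zinc carries two transferable groups. Fallback: a Nozaki–Hiyama–Kishi coupling. Starting from 10, hydrozirconation to 11 and quenching with iodine would give (E)-triethyl((4-iodo-2-methylbut-3-en-2-yl)oxy)silane F5, which would be added to 8 with CrCl2 and catalytic NiCl2 in DMF to rejoin the route at 13.

**Step 9.** Configuration at C2 may be lost by ring–chain tautomerism once the hemiketal is free in a medium that contains pyridine and fluoride, the more so if the tertiary TES ether is slow and long exposure is needed. Fallback: the ketal oxygen would carry a 4-methoxybenzyl group, so that the last unveiling is an oxidation under neutral conditions. Starting from 3, acetal exchange with 4-methoxybenzyl alcohol (PPTS, toluene, molecular sieves) would give 2-((4-methoxybenzyl)oxy)-4-methylbenzofuran-3(2H)-one F6. The allylation of step 8 with 14 would give the 4-methoxybenzyl ketal F7. HF·pyridine would remove the TES group while the ketal is still locked and give the hydroxy 4-methoxybenzyl ketal F8. DDQ in CH2Cl2/pH 7 buffer at 0 °C would then return to the route at 16.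

## Further compounds

F1 | step 8 | racemic 2-((tert-butyldimethylsilyl)oxy)-4-methyl-2-((2E,6E,9E)-3,7,11-trimethyl-8-oxo-11-((triethylsilyl)oxy)dodeca-2,6,9-trien-1-yl)benzofuran-3(2H)-one | C/C(=C\CC1(O[Si](C)(C)C(C)(C)C)Oc2cccc(C)c2C1=O)CC/C=C(\C)C(=O)/C=C/C(C)(C)O[Si](CC)(CC)CC
F2 | step 2 | 2-bromo-1-(2-hydroxy-6-methylphenyl)ethan-1-one | Cc1cccc(O)c1C(=O)CBr
F3 | step 2 | 4-methylbenzofuran-3(2H)-one | Cc1cccc2OCC(=O)c12
F4 | step 2 | tert-butyldimethyl((4-methylbenzofuran-3-yl)oxy)silane | Cc1cccc2occ(O[Si](C)(C)C(C)(C)C)c12
F5 | step 6 | (E)-triethyl((4-iodo-2-methylbut-3-en-2-yl)oxy)silane | CC[Si](CC)(CC)OC(C)(C)/C=C/I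
F6 | step 9 | 2-((4-methoxybenzyl)oxy)-4-methylbenzofuran-3(2H)-one (racemic) | COc1ccc(COC2Oc3cccc(C)c3C2=O)cc1
F7 | step 9 | (R)-2-((4-methoxybenzyl)oxy)-4-methyl-2-((2E,6E,9E)-3,7,11-trimethyl-8-oxo-11-((triethylsilyl)oxy)dodeca-2,6,9-trien-1-yl)benzofuran-3(2H)-one | C/C(=C\C[C@@]1(OCc2ccc(OC)cc2)Oc2cccc(C)c2C1=O)CC/C=C(\C)C(=O)/C=C/C(C)(C)O[Si](CC)(CC)CC
F8 | step 9 | (R)-2-((2E,6E,9E)-11-hydroxy-3,7,11-trimethyl-8-oxododeca-2,6,9-trien-1-yl)-2-((4-methoxybenzyl)oxy)-4-methylbenzofuran-3(2H)-one | C/C(=C\C[C@@]1(OCc2ccc(OC)cc2)Oc2cccc(C)c2C1=O)CC/C=C(\C)C(=O)/C=C/C(C)(C)O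
A1 | alternative 1 | 2-((2E,6E,9E)-11-hydroxy-3,7,11-trimethyl-8-oxododeca-2,6,9-trien-1-yl)-4-methylbenzofuran-3(2H)-one (racemic) | C/C(=C\CC1Oc2cccc(C)c2C1=O)CC/C=C(\C)C(=O)/C=C/C(C)(C)O
A2 | alternative 2 | 4-hydroxy-3-((2E,6E,9E)-11-hydroxy-3,7,11-trimethyl-8-oxododeca-2,6,9-trien-1-yl)-5-methyl-2H-chromen-2-one | C/C(=C\CC1=C(O)c2c(C)cccc2OC1=O)CC/C=C(\C)C(=O)/C=C/C(C)(C)O
A3 | alternative 2 | (4E,8E,11E)-13-hydroxy-1-(2-hydroxy-6-methylphenyl)-5,9,13-trimethyltetradeca-4,8,11-triene-1,2,10-trione | C/C(=C\CC(=O)C(=O)c1c(C)cccc1O)CC/C=C(\C)C(=O)/C=C/C(C)(C)O
A4 | alternative 2 | (S)-2-((2E,6E,9E)-11-hydroxy-3,7,11-trimethyl-8-oxododeca-2,6,9-trien-1-yl)-4-methyl-3-oxo-2,3-dihydrobenzofuran-2-yl 2-methylpropanoate | C/C(=C\C[C@@]1(OC(=O)C(C)C)Oc2cccc(C)c2C1=O)CC/C=C(\C)C(=O)/C=C/C(C)(C)O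
A5 | alternative 3 | 2-formyl-3-methylphenyl (3E,7E,10E)-12-hydroxy-4,8,12-trimethyl-9-oxotrideca-3,7,10-trienoate | C/C(=C\CC(=O)Oc1cccc(C)c1C=O)CC/C=C(\C)C(=O)/C=C/C(C)(C)O
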